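| flask | substrate | partner | second reagent | remark | time |
|---|---|---|---|---|---|
| larch | 0.16 M | 1 equiv | 1.05 equiv | run made earlier |  |
| ash | 0.16 M | 2.2 equiv | 1.05 equiv | run made earlier |  |
| flask | 0.16 M | 1.50 equiv | 1.05 equiv |  | 12 h |

| run | time / h | target / % | side product B / % |
|---|---|---|---|
| larch | 2.00 | 14.8 | 64.2 |
| larch | 4.00 | 15.7 | 63.8 |
| larch | 6.00 | 14.6 | 64.6 |
| larch | 8.00 | 15.0 | 64.6 |
| larch | 10.0 | 14.3 | 64.9 |
| larch | 12.0 | 14.9 | 65.2 |
| ash | 2.00 | 16.8 | 73.7 |
| ash | 4.00 | 17.1 | 74.7 |
| ash | 6.00 | 18.3 | 74.3 |
| ash | 8.00 | 17.0 | 74.2 |
| ash | 10.0 | 17.8 | 74.2 |
| ash | 12.0 | 17.5 | 74.4 |

(readings scatter by 0.5 percentage points)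

- a reading or a percentage of target counts all its forms, free or not
- the reaction counts as stopped when no species that holds the substrate changes by six tenths of a point or more over the second half of the time

- which holds at 12 h: what has brought the reaction to rest, or that it has not come to rest (all of the substrate has reacted / the partner has run out first / the second reagent has run out first / forward and back rates have come level / it is still moving)
- how much target there is at 12 h, in percent of the substrate charged
- how much side product B there is at 12 h, in percent of the substrate charged

Side product B over target read 4.34 in larch and 4.26 in ash, although partner went from 1 equiv to 2.2 equiv. So I took target as a steady 18.9% of what was seen.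

Why, then, did the seen total stand at 79.4% in larch and 91.7% in ash? I read the gap as an unmeasured product of a rival path that needs no partner, and supposed seen plus gap to make up the whole charge. The readings could not exclude a halted equilibrium.

Substrate then divides in the ratio of partner to a constant, and integrating as partner falls gives: gap = constant × ln(partner charged / partner remaining), all as shares of the substrate charged. Larch read 13.0% and ash 15.5%, mean 14.2%: the rival strength, the partner level at which both paths take substrate equally (a selectivity factor turned over).

For the flask at 1.50 equiv this gave a gap of 12.6%, hence my 16.5% target and 70.9% side product B, with the substrate reacted.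

The forecast said forward and back rates have come level, with 16.7% target and 71.3% side product B: “Conversion that stops short yet rises with partner points to equilibrium”. We parted on how the flask stops.

The flask gave all of the substrate has reacted, 16.7% target and 71.3% side product B.

    substrate + partner → intermediate (k = 0.0350 M⁻¹ s⁻¹)
    second reagent + intermediate → target (k = 0.0180 M⁻¹ s⁻¹)
    substrate + second reagent → side product A (k = 0.00522 M⁻¹ s⁻¹)
    intermediate → side product B (k = 0.0109 s⁻¹)
    crystals ⇌ target, rate k5*(cs5 - [target]) while solid is left; crystals form when [target] > cs5 (solubility = 0.0850 M, k = 0.445 s⁻¹)

The flask held 0% substrate at 1.20 h. Its target stood low mainly because intermediate turned into side product B: the same run without that step gave 89.0% target against 16.7%. The gap was side product A, 12.0% against my 12.6%. Carried to the neighbour flask with 0.380 equiv partner, rival strength 14.2% gives a gap of 62.5%. That neighbour, with 0.133% of its partner remaining, held 62.1% side product A.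

All runs were generated by integration with made-up constants; noise was put on by code.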